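**Plan**

1. Retrosynthetic cuts: first the two MOM ethers, then the enone Cα=Cβ bond (aldol) to acetylchroman 12 and aldehyde 14. Ring C is then cut at C4–C3 and O1–C2 together, to ortho-quinone methide 11 and diene 10. Last, the acetyl and CH2OMe groups on ring A are cut back to 5-methoxyresorcinol.
2. Enabling feature: in ring C (O1–C2–C3–C4–C4a–C8a) C4 is a bare benzylic CH2 ortho to the phenolic oxygen O1, so C4=C4a–C8a=O1 is an ortho-quinone methide. C2(Me2)–C3(H) with its CH2CH=CMe2 arm is one double bond of the C2v-symmetric 2,6-dimethylhepta-2,5-diene; the second, untouched double bond is the prenyl group.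
3. Forward order: ring A is bought and substituted by two directed metalations (steps 1–4). Ring C is closed on it by an oxa-(4+2) cycloaddition (step 6). Ring B is joined by Claisen–Schmidt condensation (step 8), and deprotection ends the route (step 9).
4. Stereochemistry: C3 (R) is set in step 6 by a chiral Brønsted acid and carries no acidic hydrogen afterwards. The E-enone arises under thermodynamic control in step 8.

Key step: step 6

Assumption: the enantiomer of the acid catalyst of step 6 is chosen to deliver the (3R)-chroman.

**Route**

Step 1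
Reactants: 1 5-methoxyresorcinol
Product: 2 1-methoxy-3,5-bis(methoxymethoxy)benzene
Conditions: NaH (2.4 equiv), MOMCl (2.4 equiv), DMF, 0 °C to rt
Reagents that add atoms: chloromethyl methyl ether (MOMCl), COCCl
Why: Williamson O-alkylation of both phenoxides (MOM protection) should install the two directing groups needed for the metalations that follow.

Step 2
Reactants: 2 1-methoxy-3,5-bis(methoxymethoxy)benzene
Product: 4 5-methoxy-2-(methoxymethyl)-1,3-bis(methoxymethoxy)benzene, via aryllithium 3 (not isolated)
Conditions: n-BuLi (1.1 equiv), THF, 0 °C, 1 h; then MOMCl (1.3 equiv), –78 °C to rt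
Reagents that add atoms: chloromethyl methyl ether (MOMCl), COCCl
Why: Directed ortho-metalation should take place at the C–H flanked by both OMOM groups, the most acidic and doubly chelated site, and C-alkylation of the aryllithium by the reactive α-chloro ether gives the benzylic methyl ether that later serves as the latent ortho-quinone methide.

Step 3
Reactants: 4 5-methoxy-2-(methoxymethyl)-1,3-bis(methoxymethoxy)benzene
Product: 6 1-[6-methoxy-3-(methoxymethyl)-2,4-bis(methoxymethoxy)phenyl]ethan-1-one, via aryllithium 5 (not isolated)
Conditions: n-BuLi (1.2 equiv), THF, 0 °C, 1 h; then N-methoxy-N-methylacetamide (1.5 equiv), –78 °C to 0 °C; then H2O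
Reagents that add atoms: N-methoxy-N-methylacetamide, CC(=O)N(C)OC
Why: A second directed ortho-metalation at one of the two symmetry-equivalent ring C–H positions (each between OMOM and OMe) followed by Weinreb amide acylation should stop at the ketone through the chelated tetrahedral intermediate, so the acetyl group is placed without any regiochemical choice.

Step 4
Reactants: 6 1-[6-methoxy-3-(methoxymethyl)-2,4-bis(methoxymethoxy)phenyl]ethan-1-one
Product: 7 1-[2,4-dihydroxy-6-methoxy-3-(methoxymethyl)phenyl]ethan-1-one
Conditions: HCl (1.25 M in MeOH), rt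
Reagents that add atoms: none
Why: Acid-catalysed acetal exchange with methanol should remove both MOM ethers, while the benzylic methyl ether survives because any benzylic cation formed is returned to the same ether by the solvent.

Step 5
Reactants: 8 1-bromo-3-methylbut-2-ene (prenyl bromide); 9 (2-methylprop-1-en-1-yl)magnesium bromide
Product: 10 2,6-dimethylhepta-2,5-diene
Conditions: Li2CuCl4 (3 mol%), THF, –20 °C to 0 °C; distillation
Reagents that add atoms: none
Why: Copper-catalysed cross-coupling of an alkenyl Grignard reagent with an allylic bromide should occur at the unhindered primary carbon under these conditions and so give the skipped 2,5-diene and not the branched 1,4-diene.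

Step 6
Reactants: 7 1-[2,4-dihydroxy-6-methoxy-3-(methoxymethyl)phenyl]ethan-1-one; 10 2,6-dimethylhepta-2,5-diene (5 equiv)
Product: 12 1-[(3R)-5-hydroxy-7-methoxy-2,2-dimethyl-3-(3-methylbut-2-en-1-yl)-3,4-dihydro-2H-chromen-6-yl]ethan-1-one, via ortho-quinone methide 11 (not isolated)
Conditions: 3,3'-bis(2,4,6-triisopropylphenyl)-1,1'-binaphthyl-2,2'-diyl N-triflylphosphoramide (10 mol%; the antipode that gives (3R)-12), 5 Å molecular sieves, PhMe, 0 °C to rt, slow addition of 7
Reagents that add atoms: none
Why: Proposed new method: the chiral acid should ionise the benzylic methyl ether of 7 to the acetyl-activated ortho-quinone methide 11, held as a hydrogen-bonded ion pair at its carbonyl oxygen; the CH terminus of one double bond of 10 then attacks the exocyclic CH2 while the developing tertiary cation at CMe2 is captured by that oxygen, an asynchronous inverse-electron-demand oxa-(4+2) cycloaddition that forms C4–C3 and O1–C2. The closest known reaction types are the chiral phosphoric acid catalysed cycloadditions of ortho-quinone methides (from ortho-hydroxybenzyl alcohols) with styrenes and enol ethers, and the uncatalysed cycloadditions of acylphloroglucinol ortho-quinone methides with trisubstituted terpene alkenes; enantiocontrol with an unactivated alkene is the untested part. Ring C closes by this intermolecular (4+2) mode through a six-membered transition state. The single new stereocentre C3 is set by the catalyst: the confined phosphoramide anion bound to the reacting oxygen should let the alkene approach with its CH2CH=CMe2 arm turned away from the 3,3'-aryl walls, exposing one enantiotopic face of the alkene CH. The step needs Markovnikov regiochemistry (secured by the tertiary cation character at CMe2), closure on the oxygen para to the acetyl group and not on the ortho one (secured by the hydrogen bond of the ortho hydroxyl to the acetyl C=O, which only the desired product keeps), and reaction of only one alkene of 10 (secured by its symmetry, which makes both alkenes equivalent, and by its excess).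

Step 7
Reactants: 13 2,4-dihydroxybenzaldehyde
Product: 14 2,4-bis(methoxymethoxy)benzaldehyde
Conditions: NaH (2.4 equiv), MOMCl (2.4 equiv), DMF, 0 °C to rt
Reagents that add atoms: chloromethyl methyl ether (MOMCl), COCCl
Why: MOM protection of both phenols, the chelated one included under NaH, should give a non-enolisable aldehyde that stays electrophilic in the basic aldol step.

Step 8
Reactants: 12 1-[(3R)-5-hydroxy-7-methoxy-2,2-dimethyl-3-(3-methylbut-2-en-1-yl)-3,4-dihydro-2H-chromen-6-yl]ethan-1-one; 14 2,4-bis(methoxymethoxy)benzaldehyde
Product: 15 (2E)-3-[2,4-bis(methoxymethoxy)phenyl]-1-[(3R)-5-hydroxy-7-methoxy-2,2-dimethyl-3-(3-methylbut-2-en-1-yl)-3,4-dihydro-2H-chromen-6-yl]prop-2-en-1-one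
Conditions: KOH (50% aq., 10 equiv), EtOH, rt
Reagents that add atoms: none
Why: Claisen–Schmidt condensation of the methyl ketone enolate with the aldehyde and E1cB dehydration should give the thermodynamically favoured E-enone, while C3, remote and without an acidic hydrogen, is untouched.

Step 9
Reactants: 15 (2E)-3-[2,4-bis(methoxymethoxy)phenyl]-1-[(3R)-5-hydroxy-7-methoxy-2,2-dimethyl-3-(3-methylbut-2-en-1-yl)-3,4-dihydro-2H-chromen-6-yl]prop-2-en-1-one
Product: 16 (2E)-3-(2,4-dihydroxyphenyl)-1-[(3R)-5-hydroxy-7-methoxy-2,2-dimethyl-3-(3-methylbut-2-en-1-yl)-3,4-dihydro-2H-chromen-6-yl]prop-2-en-1-one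
Conditions: HCl (3 M aq.), MeOH, rt
Reagents that add atoms: none
Why: Acid-catalysed acetal cleavage of the two aryl MOM ethers in methanol should proceed under conditions mild enough to leave the prenyl double bond, the enone and the chroman untouched.

**Compound list**

1 | 5-methoxyresorcinol (5-methoxybenzene-1,3-diol) | COc1cc(O)cc(O)c1 | starting material
2 | 1-methoxy-3,5-bis(methoxymethoxy)benzene | COCOc1cc(OC)cc(OCOC)c1 | intermediate
3 | [4-methoxy-2,6-bis(methoxymethoxy)phenyl]lithium | [Li]c1c(OCOC)cc(OC)cc1OCOC | intermediate (not isolated)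
4 | 5-methoxy-2-(methoxymethyl)-1,3-bis(methoxymethoxy)benzene | COCc1c(OCOC)cc(OC)cc1OCOC | intermediate
5 | [2-methoxy-5-(methoxymethyl)-4,6-bis(methoxymethoxy)phenyl]lithium | [Li]c1c(OC)cc(OCOC)c(COC)c1OCOC | intermediate (not isolated)
6 | 1-[6-methoxy-3-(methoxymethyl)-2,4-bis(methoxymethoxy)phenyl]ethan-1-one | CC(=O)c1c(OC)cc(OCOC)c(COC)c1OCOC | intermediate
7 | 1-[2,4-dihydroxy-6-methoxy-3-(methoxymethyl)phenyl]ethan-1-one | CC(=O)c1c(OC)cc(O)c(COC)c1O | intermediate
8 | 1-bromo-3-methylbut-2-ene (prenyl bromide) | CC(C)=CCBr | starting material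
9 | (2-methylprop-1-en-1-yl)magnesium bromide | CC(C)=C[Mg]Br | starting material
10 | 2,6-dimethylhepta-2,5-diene | CC(C)=CCC=C(C)C | intermediate
11 | 4-acetyl-5-hydroxy-3-methoxy-6-methylidenecyclohexa-2,4-dien-1-one (ortho-quinone methide) | C=C1C(=O)C=C(OC)C(C(C)=O)=C1O | intermediate (not isolated)
12 | 1-[(3R)-5-hydroxy-7-methoxy-2,2-dimethyl-3-(3-methylbut-2-en-1-yl)-3,4-dihydro-2H-chromen-6-yl]ethan-1-one | COc1cc2c(c(O)c1C(C)=O)C[C@@H](CC=C(C)C)C(C)(C)O2 | intermediate
13 | 2,4-dihydroxybenzaldehyde | O=Cc1ccc(O)cc1O | starting material
14 | 2,4-bis(methoxymethoxy)benzaldehyde | COCOc1ccc(C=O)c(OCOC)c1 | intermediate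
15 | (2E)-3-[2,4-bis(methoxymethoxy)phenyl]-1-[(3R)-5-hydroxy-7-methoxy-2,2-dimethyl-3-(3-methylbut-2-en-1-yl)-3,4-dihydro-2H-chromen-6-yl]prop-2-en-1-one | COCOc1ccc(/C=C/C(=O)c2c(OC)cc3c(c2O)C[C@@H](CC=C(C)C)C(C)(C)O3)c(OCOC)c1 | intermediate
16 | (2E)-3-(2,4-dihydroxyphenyl)-1-[(3R)-5-hydroxy-7-methoxy-2,2-dimethyl-3-(3-methylbut-2-en-1-yl)-3,4-dihydro-2H-chromen-6-yl]prop-2-en-1-one | COc1cc2c(c(O)c1C(=O)/C=C/c1ccc(O)cc1O)C[C@@H](CC=C(C)C)C(C)(C)O2 | target

**Step count**

Total: 9 steps. Longest linear sequence: 7 steps (steps 1, 2, 3, 4, 6, 8 and 9).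

**Steps most likely to fail**

Step 6. The catalyst may discriminate the two faces of the unactivated alkene poorly, and Friedel–Crafts self-alkylation of the electron-rich arene by the ortho-quinone methide may outrun the cycloaddition. The fallback gives up catalyst control and uses known chemistry. It sets out from 7 and 10: heating the two in 1,1,1,3,3,3-hexafluoropropan-2-ol at 50 °C without any chiral additive should give, by the well-precedented uncatalysed cycloaddition of acylphloroglucinol ortho-quinone methides with trisubstituted alkenes, the racemic acetylchroman F1. Preparative chromatography of F1 on a chiral stationary phase (amylose tris(3,5-dimethylphenylcarbamate), hexane/i-PrOH) then delivers the (3R)-enantiomer, and the route is rejoined at 12.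

Step 3. Deprotonation at the benzylic CH2 next to the ether oxygen, followed by Wittig rearrangement, may compete with ring metalation. The fallback replaces deprotonation by halogenation and halogen–metal exchange. It sets out from 4: N-iodosuccinimide (1.0 equiv) in MeCN at 0 °C should iodinate one of the two equivalent ring positions to give the aryl iodide F2. Iodine–magnesium exchange with i-PrMgCl·LiCl in THF at –20 °C gives the arylmagnesium chloride F3 (not isolated), and acylation with N-methoxy-N-methylacetamide returns to the route at 6.

Step 9. Under acid, the freed 2-hydroxyl of ring B may cyclise onto the protonated enone (benzopyrylium formation), the chalcone may close to a flavanone, or the prenyl double bond may add solvent. The fallback changes the protecting group to one removed without acid. It sets out from 13: allyl bromide and K2CO3 in DMF should give 2,4-bis(allyloxy)benzaldehyde F4. Claisen–Schmidt condensation of F4 with 12 (KOH, EtOH, rt) gives the bis-allyl chalcone F5. Tsuji–Trost deallylation of F5 with Pd(PPh3)4 (5 mol%, zerovalent palladium) and morpholine in THF at rt returns to the route at 16.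

**Further compounds**

F1 | step 6 | racemic 1-[5-hydroxy-7-methoxy-2,2-dimethyl-3-(3-methylbut-2-en-1-yl)-3,4-dihydro-2H-chromen-6-yl]ethan-1-one | COc1cc2c(c(O)c1C(C)=O)CC(CC=C(C)C)C(C)(C)O2
F2 | step 3 | 2-iodo-1-methoxy-4-(methoxymethyl)-3,5-bis(methoxymethoxy)benzene | COCc1c(OCOC)cc(OC)c(I)c1OCOC
F3 | step 3 | [2-methoxy-5-(methoxymethyl)-4,6-bis(methoxymethoxy)phenyl]magnesium chloride | COCc1c(OCOC)cc(OC)c([Mg]Cl)c1OCOC
F4 | step 9 | 2,4-bis(prop-2-en-1-yloxy)benzaldehyde | C=CCOc1ccc(C=O)c(OCC=C)c1
F5 | step 9 | (2E)-3-[2,4-bis(prop-2-en-1-yloxy)phenyl]-1-[(3R)-5-hydroxy-7-methoxy-2,2-dimethyl-3-(3-methylbut-2-en-1-yl)-3,4-dihydro-2H-chromen-6-yl]prop-2-en-1-one | C=CCOc1ccc(/C=C/C(=O)c2c(OC)cc3c(c2O)C[C@@H](CC=C(C)C)C(C)(C)O3)c(OCC=C)c1
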